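(Readings and results were generated by integration for substances that don't exist.)

The left-handed product of the birch run slows as it climbs, and that run is the flask asked about, followed so far. Free catalyst binds either substrate, partner turns each bound substrate into its product, and protic impurity quenches partner on the side.

| flask | left-handed substrate | right-handed substrate | partner | protic impurity | free catalyst | temperature | remark | time |
|---|---|---|---|---|---|---|---|---|
| birch | 0.014 M | 0.014 M | 1.2 equiv | 7 mM | 0.11 mol% | 90 °C | the very flask that is asked about, followed so far |  |
| larch | 0.014 M | 0.014 M | 1.2 equiv | 14 mM | 0.11 mol% | 96 °C | run made earlier |  |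
| flask | 0.014 M | 0.014 M | 1.20 equiv | 7.00 mM | 0.11 mol% | 90 °C |  | 12 h |

| run | time / h | left-handed product / % | left-handed substrate / % |
|---|---|---|---|
| birch | 0.833 | 9.5 | 40.7 |
| birch | 1.33 | 13.6 | 35.7 |
| birch | 2.00 | 18.4 | 31.7 |
| birch | 2.50 | 20.1 | 29.5 |
| birch | 4.00 | 26.7 | 23.7 |
| birch | 6.00 | 31.2 | 19.3 |
| birch | 10.0 | 33.9 | 15.2 |
| larch | 0.333 | 5.5 | 44.0 |
| larch | 1.00 | 12.4 | 37.2 |
| larch | 1.50 | 16.7 | 33.2 |
| larch | 2.50 | 21.2 | 28.7 |
| larch | 4.00 | 26.4 | 23.7 |
| larch | 5.00 | 28.0 | 21.8 |
| larch | 6.00 | 29.4 | 20.8 |

(standard deviation of a reading: 0.5 percentage points)

- free catalyst is single-handed; left-handed substrate and right-handed substrate are mirror images of each other, charged as a racemate, each of them at the stated concentration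
- removed left-handed product is counted in
- steps under discussion: free catalyst + right-handed substrate <-> catalyst intermediate B; free catalyst <-> dormant form; partner + catalyst intermediate B -> free catalyst + right-handed product; partner + protic impurity -> quenched reagent; partner + catalyst intermediate A -> free catalyst + left-handed product; free catalyst + left-handed substrate <-> catalyst intermediate A
- additions bring no volume worth counting

- alpha: at 12 h add free catalyst, 100% of the amount charged, then wait 25 h
- zeta: at 12 h raise the temperature by 25 K, then wait 25 h
- delta: change nothing and wait 25 h more
- eta: at 12 h take out 90% of the left-handed product then present, then wait 25 h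
- epsilon: at 12 h add partner, 50.0% of the amount charged, then wait 25 h

- left-handed product, in percent of the left-handed substrate and right-handed substrate together first charged, at 12 h
- the option that brings most further left-handed product ("none" if no option brings more than 2 percentage points) (alpha / zeta / delta / eta / epsilon / none)
- left-handed product present, with what was taken out counted in, in percent of the left-handed substrate and right-handed substrate together first charged, after alpha
- left-handed product present, with what was taken out counted in, in percent of the left-handed substrate and right-handed substrate together first charged, after zeta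

The loss of left-handed substrate can be read as a pseudo-first-order constant, taken here as proportional to partner left while catalyst holds steady. In birch it reads 0.214 h⁻¹ at product 14.0% and 0.0740 h⁻¹ at 30.3%. If partner falls in step with product, the straight line through these pairs reaches zero at a roof:

roof = 38.9% of the charge

Partner charged is 0.600 of both substrates together, so one unit of left-handed product costs:

price = 1.54 units of partner

The excess over one goes to right-handed product and quenching. The number that carries this is the cover 0.779, the equivalents of partner charged over the price. Below one, at this price, the reckoning makes partner the limiting reagent and stops the product at the roof.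

One number is not enough: larch, with the same equivalents, reads a cover of 0.683, lower, hotter and with twice the impurity. Fading catalyst could bend the line in a like way, so this reckoning commits to partner without proving it.

Carried from the last birch reading, the line gives 35.2% at 12 h. Alpha, zeta, delta and eta add no partner, while epsilon lifts the reckoned cover to 1.17, above one, so this reckoning chooses epsilon.

The forecast differs on the choice, with 35.5%, alpha as best, 46% after alpha and 38.5% after zeta: “I lean towards catalyst loss, though not firmly”.

The flask gives 35.1%, 36.6% after alpha and 36.2% after zeta. The best option is epsilon, which brings 12 percentage points.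

    free catalyst + right-handed substrate ⇌ catalyst intermediate B (K = 80.0 L mol⁻¹, k = 1.30 × 10⁵ L mol⁻¹ h⁻¹, Ea = 57.0 kJ mol⁻¹, ΔH = −30.0 kJ mol⁻¹)
    free catalyst ⇌ dormant form (K = 0.480, k = 0.0300 h⁻¹, Ea = 110 kJ mol⁻¹, ΔH = −58.0 kJ mol⁻¹)
    partner + catalyst intermediate B → free catalyst + right-handed product (k = 16000 L mol⁻¹ h⁻¹, Ea = 70.0 kJ mol⁻¹)
    partner + protic impurity → quenched reagent (k = 6.20 L mol⁻¹ h⁻¹, Ea = 65.0 kJ mol⁻¹)
    partner + catalyst intermediate A → free catalyst + left-handed product (k = 39000 L mol⁻¹ h⁻¹, Ea = 41.0 kJ mol⁻¹)
    free catalyst + left-handed substrate ⇌ catalyst intermediate A (K = 120 L mol⁻¹, k = 2.10 × 10⁵ L mol⁻¹ h⁻¹, Ea = 49.0 kJ mol⁻¹, ΔH = −20.0 kJ mol⁻¹)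
    (constants at 90 °C)

The neighbouring flask with 4.80 equiv of partner is reckoned, at the same price, to have a cover of 3.12, above one, so the reckoning expects its left-handed substrate to be consumed. At 12.0 h that neighbour holds left-handed product 50.0% and left-handed substrate 0%, with partner at 48.7% of its charge.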